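**Plan**

- Ring labels: A = terminal 3,5-dihydroxyphenoxy ring; B and C = the two benzo rings of the dibenzofuran (B carries A–O on B1; C is shared with the dioxin); D = outer benzo ring of the dioxin; E–F = biaryl; G, H = last two rings of the ether chain. Ring C: C1 (furan O), C3 (OH), C4 and C5 (dioxin O), C6 (bond to B5). Ring D: D1 (O to C5), D2 and D4 (OH), D5 (O–E1), D6 (O to C4).
- Cuts, in retrosynthetic order: sixteen O–Me bonds; ethers F6–O–G1 and D5–O–E1 (Ullmann; E–F biaryl by homocoupling, G6–O–H1 by Ullmann/Dakin); dioxin bond O(D6)–C4 (anodic C–H/O–H coupling); ether C5–O–D1 (Ullmann); furan C–C bond B5–C6 (decarboxylative arylation); ethers C1–O–B6 (SNAr) and A–O–B1 (Ullmann).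
- Forward order: A–O–B, B–O–C, furan ring (B/C), C–O–D, dioxin ring, D–O–E(F), F–O–G(H), global demethylation. All eight benzene rings are bought; methyl ethers are the permanent protection.
- Enabling feature: in seco-phenol 17 the D6–OH hangs on the C5–O–D1 tether beside C4–H. C4 is the only unsubstituted carbon of the electron-rich dibenzofuran ring C that this oxygen can reach (six-membered ring), and it is para to the furan oxygen on C1. The D2 formyl group first activates D1–Br, then shields ring D from the anode, and finally becomes D2–OH.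
- Stereochemistry: there is no stereocentre; the E–F biaryl axis (tetra-ortho-oxygenated in the target) arises racemic in step 18 and is carried through unchanged.

Key step: step 13

Remark: the target SMILES defines no configuration for the E–F biaryl axis, so no atroposelective control is attempted.

**Step 1**
Reactants: 1 3,5-dimethoxyphenol; 2 2-bromo-3,5-dimethoxybenzaldehyde
Product: 3 2-(3,5-dimethoxyphenoxy)-3,5-dimethoxybenzaldehyde
Conditions: CuI (10 mol%), picolinic acid (20 mol%), K3PO4, DMSO, 90 °C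
Reagents that add atoms: none
Why: Ullmann-type Cu-catalysed O-arylation, in which the ortho-formyl group activates the flanked C–Br bond of 2 and the unhindered phenol 1 forms the A–O–B1 ether.

**Step 2**
Reactants: 3
Product: 5 2-(3,5-dimethoxyphenoxy)-3,5-dimethoxyphenol, via aryl formate 4 (not isolated)
Conditions: mCPBA, CH2Cl2, 0 °C to rt; then K2CO3 (cat.), MeOH, rt
Reagents that add atoms: mCPBA (3-chloroperoxybenzoic acid), OOC(=O)c1cccc(Cl)c1
Why: Baeyer–Villiger (Dakin-type) oxidation, in which the ortho-aryloxy aryl group migrates to oxygen and methanolysis of formate 4 frees the B6 hydroxyl that becomes the furan oxygen.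

**Step 3**
Reactants: 5; 6 2,6-difluoro-4-methoxybenzaldehyde
Product: 7 2-[2-(3,5-dimethoxyphenoxy)-3,5-dimethoxyphenoxy]-6-fluoro-4-methoxybenzaldehyde
Conditions: K2CO3, DMF, 70 °C (6 in 1.5-fold excess)
Reagents that add atoms: none
Why: SNAr of one of the two equivalent fluorides ortho to the formyl group of 6 by the phenoxide of 5, the new aryloxy donor slowing a second substitution.

**Step 4**
Reactants: 7
Product: 8 2-[2-(3,5-dimethoxyphenoxy)-3,5-dimethoxyphenoxy]-4-methoxy-6-[2-(trimethylsilyl)ethoxy]benzaldehyde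
Conditions: Me3SiCH2CH2OH, NaH, THF, 0 °C to rt
Reagents that add atoms: 2-(trimethylsilyl)ethanol, C[Si](C)(C)CCO
Why: SNAr of the remaining ortho-fluoride by a primary alkoxide installs a fluoride-labile ether on C5–O that has no arene C–H able to compete in the palladation of step 6.

**Step 5**
Reactants: 8
Product: 9 2-[2-(3,5-dimethoxyphenoxy)-3,5-dimethoxyphenoxy]-4-methoxy-6-[2-(trimethylsilyl)ethoxy]benzoic acid
Conditions: NaClO2, NaH2PO4, 2-methyl-2-butene (excess), t-BuOH–THF–H2O, 0 °C to rt
Reagents that add atoms: NaClO2 (sodium chlorite), [Na+].[O-]Cl=O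
Why: Pinnick oxidation of the hindered electron-rich aldehyde, the excess alkene trapping HOCl before it can chlorinate ring A.

**Step 6**
Reactants: 9
Product: 10 4-(3,5-dimethoxyphenoxy)-1,3,7-trimethoxy-9-[2-(trimethylsilyl)ethoxy]dibenzo[b,d]furan
Conditions: Pd(O2CCF3)2 (15 mol%), Ag2CO3 (3 equiv), DMSO–1,4-dioxane (1:19), 150 °C
Reagents that add atoms: none
Why: Pd/Ag decarboxylative intramolecular direct arylation of a 2-aryloxybenzoic acid, in which the 2,6-dioxygenated carboxylate loses CO2 at silver, the aryl group passes to divalent palladium and C–H palladation at B5, the only free carbon ortho to the B6–O ether, closes the furan ring.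

**Step 7**
Reactants: 10
Product: 11 4-(3,5-dimethoxyphenoxy)-1,3,7-trimethoxydibenzo[b,d]furan-9-ol
Conditions: CsF, DMF, 80 °C; then 1 M HCl
Reagents that add atoms: none
Why: Fluoride-induced β-elimination of the 2-(trimethylsilyl)ethyl ether frees the C5 hydroxyl while methyl and diaryl ethers stay intact.

**Step 8**
Reactants: 12 3,4-dihydroxy-5-methoxybenzaldehyde
Product: 13 4-(benzyloxy)-3-hydroxy-5-methoxybenzaldehyde
Conditions: BnBr (1.05 equiv), Li2CO3, DMF, 40 °C
Reagents that add atoms: benzyl bromide, BrCc1ccccc1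
Why: Regioselective Williamson etherification, the 4-OH para to the formyl group being the most acidic and the only one ionised by the weak base.

**Step 9**
Reactants: 13
Product: 14 4-(benzyloxy)-2-bromo-3-hydroxy-5-methoxybenzaldehyde
Conditions: Br2 (1.0 equiv), NaOAc, AcOH, 15 °C
Reagents that add atoms: bromine, BrBr
Why: Electrophilic aromatic bromination ortho to the free 3-OH and para to the 5-OMe, the same site as in the bromination of isovanillin to its 2-bromo derivative, puts bromine on D1.

**Step 10**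
Reactants: 14
Product: 15 4-(benzyloxy)-2-bromo-5-methoxy-3-(methoxymethoxy)benzaldehyde
Conditions: MOMCl, i-Pr2NEt, CH2Cl2, 0 °C to rt
Reagents that add atoms: chloromethyl methyl ether, COCCl
Why: Acetal (MOM) protection of the D6 phenol keeps an ortho-bromophenoxide out of the next copper coupling and is orthogonal to the benzyl ether on D5.

**Step 11**
Reactants: 11; 15
Product: 16 4-(benzyloxy)-2-{[4-(3,5-dimethoxyphenoxy)-1,3,7-trimethoxydibenzo[b,d]furan-9-yl]oxy}-5-methoxy-3-(methoxymethoxy)benzaldehyde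
Conditions: CuI (20 mol%), picolinic acid (40 mol%), K3PO4, DMSO, 100 °C
Reagents that add atoms: none
Why: Ullmann-type Cu-catalysed O-arylation, the ortho-formyl group again activating the flanked C–Br bond, and 11 offering a single hydroxyl so that only the C5–O–D1 ether can form.

**Step 12**
Reactants: 16
Product: 17 4-(benzyloxy)-2-{[4-(3,5-dimethoxyphenoxy)-1,3,7-trimethoxydibenzo[b,d]furan-9-yl]oxy}-3-hydroxy-5-methoxybenzaldehyde
Conditions: HCl (3 M in MeOH), THF, 45 °C; aqueous work-up
Reagents that add atoms: none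
Why: Acid-catalysed transacetalisation removes the MOM group as dimethoxymethane and frees the D6 hydroxyl, with benzyl, methyl and diaryl ethers stable.

**Step 13**
Reactants: 17
Product: 18 benzofuro-fused dibenzo[1,4]dioxin aldehyde: 17 with the D6 oxygen bonded to C4 of ring C (dibenzofuran C8); D2 = CHO, D5 = OBn, D4, C3, B2, B4 = OMe, ring A = 3,5-dimethoxyphenoxy on B1
Conditions: graphite anode, Pt cathode, undivided cell, constant current 2 mA cm−2, 2.2 F mol−1, Bu4NBF4 (0.1 M), (CF3)2CHOH–CH2Cl2 (4:1), 5 mM, rt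
Reagents that add atoms: none
Why: Proposed new method: anodic one-electron oxidation of the electron-rich planar dibenzofuran (rings B and C) in hexafluoroisopropanol should give an arene radical cation, the D6 hydroxyl adds to C4, and loss of a second electron and two protons (H2 at the cathode) re-aromatises ring C, so the C4–H/O–H pair is joined without a halogen. The closest known reaction types are anodic intramolecular dehydrogenative C–H/O–H couplings such as the lactonisation of biaryl-2-carboxylic acids, anodic phenol–arene cross-coupling in fluorinated alcohols and the anodic C–O coupling of phenols to diaryl ethers; a dibenzo-1,4-dioxin has not been closed in this way. The single ring formed, the six-membered 1,4-dioxin, is closed by attack of oxygen on the arene carbon ortho to the tethering C5–O–D1 ether (formally 6-exo on the C3–C4 π bond of the oxidised ring). No stereocentre is formed. The step needs oxidation of rings B/C in preference to the ring-D phenol, which the D2 formyl group and the absence of base are meant to secure, and attack at C4 only: of the three carbons within reach, C5 (ipso, reversible spiro ketal) and C6 (ring-fusion carbon, no proton to lose) cannot give an aromatic product, and C4 is para to the furan oxygen where the radical cation is most electrophilic. Over-oxidation of the more electron-rich product is to be limited by low current density, high dilution and stopping near 2 F per mole.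

**Step 14**
Reactants: 18
Product: 20 D2 phenol (18 with CHO replaced by OH), via aryl formate 19 (not isolated)
Conditions: mCPBA, CH2Cl2, 0 °C; then K2CO3 (cat.), MeOH, rt
Reagents that add atoms: mCPBA (3-chloroperoxybenzoic acid), OOC(=O)c1cccc(Cl)c1
Why: Baeyer–Villiger (Dakin-type) oxidation, in which the aryl group bearing ortho- and para-oxygen donors migrates and turns the formyl helper into the D2 oxygen.

**Step 15**
Reactants: 20
Product: 21 D2 methyl ether (D5 still O-benzyl)
Conditions: MeI, K2CO3, DMF, rt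
Reagents that add atoms: iodomethane, CI
Why: Williamson O-methylation caps the D2 phenol so that the D5 hydroxyl freed next is the only nucleophile.

**Step 16**
Reactants: 21
Product: 22 D5 phenol of the A–D core (all other oxygens methylated)
Conditions: H2 (1 atm), Pd/C (10%), EtOAc–MeOH, rt
Reagents that add atoms: none
Why: Catalytic hydrogenolysis cleaves the single benzyl ether, nothing else in 21 being reducible.

**Step 17**
Reactants: 23 1-bromo-3,5-dimethoxybenzene
Product: 24 1-bromo-2-iodo-3,5-dimethoxybenzene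
Conditions: NIS, CF3CO2H (cat.), MeCN, rt
Reagents that add atoms: N-iodosuccinimide, O=C1CCC(=O)N1I
Why: Electrophilic aromatic iodination ortho to bromine and para to a methoxy group, the usual site of substitution in 1-halo-3,5-dimethoxybenzenes.

**Step 18**
Reactants: 24 1-bromo-2-iodo-3,5-dimethoxybenzene
Product: 25 2,2'-dibromo-4,4',6,6'-tetramethoxy-1,1'-biphenyl (racemic axis)
Conditions: Cu powder (activated, 3 equiv), DMF, 140 °C; two molecules of 24 per molecule of 25
Reagents that add atoms: 1-bromo-2-iodo-3,5-dimethoxybenzene (the second molecule of 24, joined to the first), COc1cc(Br)c(I)c(OC)c1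
Why: Classical Ullmann reductive homocoupling, in which two molecules of 24 are joined at their iodine-bearing carbons with loss of both iodides to copper, selective for C–I over C–Br, builds the C2-symmetric tetra-ortho-substituted E–F biaryl as a racemate.

**Step 19**
Reactants: 22; 25
Product: 26 aryl bromide: 22 O-arylated on D5 by one ring (E) of 25, F6–Br retained
Conditions: 25 (3 equiv), CuI (20 mol%), picolinic acid (40 mol%), K3PO4, DMSO, 110 °C
Reagents that add atoms: none
Why: Ullmann-type O-arylation of the 2,6-dioxygenated phenol with an excess of the C2-symmetric dibromide so that only one C–Br reacts, the racemic E–F axis of 25 being carried through unchanged.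

**Step 20**
Reactants: 27 2,4,6-trimethoxyphenol; 28 2-bromo-4,6-dimethoxybenzaldehyde
Product: 29 2,4-dimethoxy-6-(2,4,6-trimethoxyphenoxy)benzaldehyde
Conditions: CuI (10 mol%), picolinic acid (20 mol%), K3PO4, DMSO, 90 °C
Reagents that add atoms: none
Why: Ullmann-type O-arylation of a 2,6-disubstituted phenol with an ortho-formyl-activated aryl bromide forms the G6–O–H1 ether.

**Step 21**
Reactants: 29
Product: 31 2,4-dimethoxy-6-(2,4,6-trimethoxyphenoxy)phenol, via aryl formate 30 (not isolated)
Conditions: mCPBA, CH2Cl2, 0 °C to rt; then K2CO3 (cat.), MeOH, rt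
Reagents that add atoms: mCPBA (3-chloroperoxybenzoic acid), OOC(=O)c1cccc(Cl)c1
Why: Baeyer–Villiger (Dakin-type) oxidation of a 2,4,6-trioxygenated benzaldehyde gives the G1 hydroxyl between G2–OMe and the G6 aryloxy group.

**Step 22**
Reactants: 26; 31
Product: 32 hexadeca-O-methyl ether of the target
Conditions: 31 (3 equiv), CuI (30 mol%), picolinic acid (60 mol%), K3PO4, DMSO, 120 °C
Reagents that add atoms: none
Why: Ullmann-type O-arylation joins the F6–O–G1 ether, the cheap phenol 31 being used in excess against the advanced bromide.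

**Step 23**
Reactants: 32
Product: 33 target compound (CNP0192765.0)
Conditions: BBr3 (40 equiv), CH2Cl2, −78 °C to rt; then H2O, 0 °C
Reagents that add atoms: none
Why: Lewis-acid ether cleavage, in which bromide attacks the O-methyl carbon of each of the sixteen boron-complexed aryl methyl ethers while diaryl ether, furan and dioxin C–O bonds are inert.

**Compound list**

1 | 3,5-dimethoxyphenol | COc1cc(O)cc(OC)c1 | starting material
2 | 2-bromo-3,5-dimethoxybenzaldehyde | COc1cc(C=O)c(Br)c(OC)c1 | starting material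
3 | 2-(3,5-dimethoxyphenoxy)-3,5-dimethoxybenzaldehyde | COc1cc(OC)cc(Oc2c(C=O)cc(OC)cc2OC)c1 | intermediate
4 | 2-(3,5-dimethoxyphenoxy)-3,5-dimethoxyphenyl formate | COc1cc(OC)cc(Oc2c(OC=O)cc(OC)cc2OC)c1 | intermediate
5 | 2-(3,5-dimethoxyphenoxy)-3,5-dimethoxyphenol | COc1cc(OC)cc(Oc2c(O)cc(OC)cc2OC)c1 | intermediate
6 | 2,6-difluoro-4-methoxybenzaldehyde | COc1cc(F)c(C=O)c(F)c1 | starting material
7 | 2-[2-(3,5-dimethoxyphenoxy)-3,5-dimethoxyphenoxy]-6-fluoro-4-methoxybenzaldehyde | COc1cc(OC)cc(Oc2c(Oc3cc(OC)cc(F)c3C=O)cc(OC)cc2OC)c1 | intermediate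
8 | 2-[2-(3,5-dimethoxyphenoxy)-3,5-dimethoxyphenoxy]-4-methoxy-6-[2-(trimethylsilyl)ethoxy]benzaldehyde | COc1cc(OC)cc(Oc2c(Oc3cc(OC)cc(OCC[Si](C)(C)C)c3C=O)cc(OC)cc2OC)c1 | intermediate
9 | 2-[2-(3,5-dimethoxyphenoxy)-3,5-dimethoxyphenoxy]-4-methoxy-6-[2-(trimethylsilyl)ethoxy]benzoic acid | COc1cc(OC)cc(Oc2c(Oc3cc(OC)cc(OCC[Si](C)(C)C)c3C(=O)O)cc(OC)cc2OC)c1 | intermediate
10 | 4-(3,5-dimethoxyphenoxy)-1,3,7-trimethoxy-9-[2-(trimethylsilyl)ethoxy]dibenzo[b,d]furan | COc1cc(OC)cc(Oc2c(OC)cc(OC)c3c2oc2cc(OC)cc(OCC[Si](C)(C)C)c23)c1 | intermediate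
11 | 4-(3,5-dimethoxyphenoxy)-1,3,7-trimethoxydibenzo[b,d]furan-9-ol | COc1cc(OC)cc(Oc2c(OC)cc(OC)c3c2oc2cc(OC)cc(O)c23)c1 | intermediate
12 | 3,4-dihydroxy-5-methoxybenzaldehyde | COc1cc(C=O)cc(O)c1O | starting material
13 | 4-(benzyloxy)-3-hydroxy-5-methoxybenzaldehyde | COc1cc(C=O)cc(O)c1OCc1ccccc1 | intermediate
14 | 4-(benzyloxy)-2-bromo-3-hydroxy-5-methoxybenzaldehyde | COc1cc(C=O)c(Br)c(O)c1OCc1ccccc1 | intermediate
15 | 4-(benzyloxy)-2-bromo-5-methoxy-3-(methoxymethoxy)benzaldehyde | COCOc1c(Br)c(C=O)cc(OC)c1OCc1ccccc1 | intermediate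
16 | 4-(benzyloxy)-2-{[4-(3,5-dimethoxyphenoxy)-1,3,7-trimethoxydibenzo[b,d]furan-9-yl]oxy}-5-methoxy-3-(methoxymethoxy)benzaldehyde | COc1cc(OC)cc(Oc2c(OC)cc(OC)c3c2oc2cc(OC)cc(Oc4c(C=O)cc(OC)c(OCc5ccccc5)c4OCOC)c23)c1 | intermediate
17 | 4-(benzyloxy)-2-{[4-(3,5-dimethoxyphenoxy)-1,3,7-trimethoxydibenzo[b,d]furan-9-yl]oxy}-3-hydroxy-5-methoxybenzaldehyde | COc1cc(OC)cc(Oc2c(OC)cc(OC)c3c2oc2cc(OC)cc(Oc4c(C=O)cc(OC)c(OCc5ccccc5)c4O)c23)c1 | intermediate
18 | dioxin aldehyde of the A–D core (D2 CHO, D5 OBn, other oxygens methylated) | COc1cc(OC)cc(Oc2c(OC)cc(OC)c3c2oc2cc(OC)c4c(c23)Oc2c(C=O)cc(OC)c(OCc5ccccc5)c2O4)c1 | intermediate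
19 | D2 formate of the A–D core (18 with CHO replaced by OCHO) | COc1cc(OC)cc(Oc2c(OC)cc(OC)c3c2oc2cc(OC)c4c(c23)Oc2c(OC=O)cc(OC)c(OCc5ccccc5)c2O4)c1 | intermediate
20 | D2 phenol of the A–D core (D5 OBn) | COc1cc(OC)cc(Oc2c(OC)cc(OC)c3c2oc2cc(OC)c4c(c23)Oc2c(O)cc(OC)c(OCc5ccccc5)c2O4)c1 | intermediate
21 | D5 benzyl ether of the permethylated A–D core | COc1cc(OC)cc(Oc2c(OC)cc(OC)c3c2oc2cc(OC)c4c(c23)Oc2c(OC)cc(OC)c(OCc5ccccc5)c2O4)c1 | intermediate
22 | D5 phenol of the permethylated A–D core | COc1cc(OC)cc(Oc2c(OC)cc(OC)c3c2oc2cc(OC)c4c(c23)Oc2c(OC)cc(OC)c(O)c2O4)c1 | intermediate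
23 | 1-bromo-3,5-dimethoxybenzene | COc1cc(Br)cc(OC)c1 | starting material
24 | 1-bromo-2-iodo-3,5-dimethoxybenzene | COc1cc(Br)c(I)c(OC)c1 | intermediate
25 | 2,2'-dibromo-4,4',6,6'-tetramethoxy-1,1'-biphenyl (racemic axis) | COc1cc(Br)c(-c2c(Br)cc(OC)cc2OC)c(OC)c1 | intermediate
26 | A–F hexamer bromide (22 carrying the E–F biaryl on D5–O, F6–Br; racemic axis) | COc1cc(OC)cc(Oc2c(OC)cc(OC)c3c2oc2cc(OC)c4c(c23)Oc2c(OC)cc(OC)c(Oc5cc(OC)cc(OC)c5-c5c(OC)cc(OC)cc5Br)c2O4)c1 | intermediate
27 | 2,4,6-trimethoxyphenol | COc1cc(OC)c(O)c(OC)c1 | starting material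
28 | 2-bromo-4,6-dimethoxybenzaldehyde | COc1cc(Br)c(C=O)c(OC)c1 | starting material
29 | 2,4-dimethoxy-6-(2,4,6-trimethoxyphenoxy)benzaldehyde | COc1cc(OC)c(Oc2cc(OC)cc(OC)c2C=O)c(OC)c1 | intermediate
30 | 2,4-dimethoxy-6-(2,4,6-trimethoxyphenoxy)phenyl formate | COc1cc(OC)c(Oc2cc(OC)cc(OC)c2OC=O)c(OC)c1 | intermediate
31 | 2,4-dimethoxy-6-(2,4,6-trimethoxyphenoxy)phenol | COc1cc(OC)c(Oc2cc(OC)cc(OC)c2O)c(OC)c1 | intermediate
32 | hexadeca-O-methyl ether of the target (racemic axis) | COc1cc(OC)cc(Oc2c(OC)cc(OC)c3c2oc2cc(OC)c4c(c23)Oc2c(OC)cc(OC)c(Oc5cc(OC)cc(OC)c5-c5c(OC)cc(OC)cc5Oc5c(OC)cc(OC)cc5Oc5c(OC)cc(OC)cc5OC)c2O4)c1 | intermediate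
33 | CNP0192765.0 | Oc1cc(O)cc(Oc2c(O)cc(O)c3c2oc2cc(O)c4c(c23)Oc2c(O)cc(O)c(Oc3cc(O)cc(O)c3-c3c(O)cc(O)cc3Oc3c(O)cc(O)cc3Oc3c(O)cc(O)cc3O)c2O4)c1 | target

**Step count and risks**

Total steps: 23. Longest linear sequence: 16 steps (1–7, 11–16, 19, 22, 23).

Steps most likely to fail:

1. Step 13 (proposed new method). The ring-D phenol may be oxidised in preference to the dibenzofuran and go on to quinoid or oligomeric material. The more electron-rich product may be over-oxidised. Reversible ipso attack at C5 may lead to aryl migration and a regioisomeric ring closure. The fallback uses only known chemistry, sets out from 11 and returns at 18. Ortho-selective bromination of the phenol (NBS, i-Pr2NH cat., CH2Cl2, 0 °C) should give 8-bromo-4-(3,5-dimethoxyphenoxy)-1,3,7-trimethoxydibenzo[b,d]furan-9-ol F1, with bromine on C4 of ring C. Ullmann coupling with 15 under the conditions of step 11 gives the bromo ether F2. Acid methanolysis of the MOM group as in step 12 gives the bromo phenol F3. An intramolecular Ullmann etherification (CuI, picolinic acid, K3PO4, DMSO, 110 °C) then closes the same O(D6)–C4 bond to give 18.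

2. Step 6. Protodecarboxylation of the aryl–silver or aryl–palladium intermediate may outrun C–H palladation at the hindered B5 position, whose bond formation builds strain between the two bay oxygens. The fallback sets out from 8 and returns at 10. Baeyer–Villiger oxidation of 8 (mCPBA, CH2Cl2) gives the aryl formate F4, which is methanolysed (K2CO3 cat., MeOH) to the phenol F5. Tf2O and pyridine convert it into the aryl triflate F6. A Pd-catalysed intramolecular direct arylation (Pd(OAc)2, PCy3·HBF4, K2CO3, DMA, 130 °C) then closes the B5–C6 bond to give 10.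

3. Step 22 (step 19 shares the same hazard). Copper insertion into the C–Br bond next to the tetra-ortho-substituted biaryl axis and attack by a 2,6-disubstituted phenoxide may both be slow, so reductive loss of bromine can win. The fallback sets out from 26 and returns at 32, changing the aryl partner from a halide to a boron compound. Bromine–lithium exchange (n-BuLi, THF, −78 °C), B(Oi-Pr)3 and aqueous work-up give the arylboronic acid F7. A Chan–Lam coupling with 31 in excess (Cu(OAc)2, pyridine, 4 Å molecular sieves, CH2Cl2, air, rt) then gives 32.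

**Further compounds**

F1 | step 13 | 8-bromo-4-(3,5-dimethoxyphenoxy)-1,3,7-trimethoxydibenzo[b,d]furan-9-ol | COc1cc(OC)cc(Oc2c(OC)cc(OC)c3c2oc2cc(OC)c(Br)c(O)c23)c1
F2 | step 13 | 4-(benzyloxy)-2-{[8-bromo-4-(3,5-dimethoxyphenoxy)-1,3,7-trimethoxydibenzo[b,d]furan-9-yl]oxy}-5-methoxy-3-(methoxymethoxy)benzaldehyde | COc1cc(OC)cc(Oc2c(OC)cc(OC)c3c2oc2cc(OC)c(Br)c(Oc4c(C=O)cc(OC)c(OCc5ccccc5)c4OCOC)c23)c1
F3 | step 13 | 4-(benzyloxy)-2-{[8-bromo-4-(3,5-dimethoxyphenoxy)-1,3,7-trimethoxydibenzo[b,d]furan-9-yl]oxy}-3-hydroxy-5-methoxybenzaldehyde | COc1cc(OC)cc(Oc2c(OC)cc(OC)c3c2oc2cc(OC)c(Br)c(Oc4c(C=O)cc(OC)c(OCc5ccccc5)c4O)c23)c1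
F4 | step 6 | 2-[2-(3,5-dimethoxyphenoxy)-3,5-dimethoxyphenoxy]-4-methoxy-6-[2-(trimethylsilyl)ethoxy]phenyl formate | COc1cc(OC)cc(Oc2c(Oc3cc(OC)cc(OCC[Si](C)(C)C)c3OC=O)cc(OC)cc2OC)c1
F5 | step 6 | 2-[2-(3,5-dimethoxyphenoxy)-3,5-dimethoxyphenoxy]-4-methoxy-6-[2-(trimethylsilyl)ethoxy]phenol | COc1cc(OC)cc(Oc2c(Oc3cc(OC)cc(OCC[Si](C)(C)C)c3O)cc(OC)cc2OC)c1
F6 | step 6 | 2-[2-(3,5-dimethoxyphenoxy)-3,5-dimethoxyphenoxy]-4-methoxy-6-[2-(trimethylsilyl)ethoxy]phenyl trifluoromethanesulfonate | COc1cc(OC)cc(Oc2c(Oc3cc(OC)cc(OCC[Si](C)(C)C)c3OS(=O)(=O)C(F)(F)F)cc(OC)cc2OC)c1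
F7 | step 22 | arylboronic acid from 26 (F6–Br replaced by B(OH)2) | COc1cc(OC)cc(Oc2c(OC)cc(OC)c3c2oc2cc(OC)c4c(c23)Oc2c(OC)cc(OC)c(Oc5cc(OC)cc(OC)c5-c5c(OC)cc(OC)cc5B(O)O)c2O4)c1
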